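**Plan**
- Retrosynthetic cuts: C7=CH2 (methylenation); C3–Br and C2–Cl (back to a ring A C2=C3 alkene through a temporary C7–O–C3 ether); C3–C4 (ring A closure); C6–C5 and C1–C2 (three-component coupling on an exocyclic enone); C6–C11 (bromonium cyclisation); C8–C9 (dianion alkylation).
- Forward order: ring B with its bromide first, then the quaternary carbon C6 with both arms, then ring A by C3–C4 closure, then the ring A halogens, last the C7 methylene.
- Stereochemistry: C10 from a catalytic enantioselective bromochlorination; C6 relayed from C10 (enolate alkylation anti to the axial C11 methyl); C2 and C3 relayed from C6 through the ether bridge (anti chloro-etherification, then bromide for oxygen with retention).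
- Enabling features: C3 is the methyl-bearing sp2 carbon of a 1-methylcyclohexene, and its neighbour C4 ends the unfunctionalised two-carbon arm C5–C4 on spiro carbon C6. A (Z)-alkenyl iodide on the C1 arm and an alkylzinc on the C5 arm, both held on C6, can therefore be joined across a six-membered ring. The C7 oxygen of ring B is 1,4 to C3 across ring A (the terpineol/cineole relationship), so it can bridge to C3.

Key step: step 10

Remark: carbons are numbered as in spiro[5.5]undecane (ring A C1–C5, spiro carbon C6, ring B C7–C11); the target is (2S,3S,6S,10R)-3,10-dibromo-2-chloro-3,11,11-trimethyl-7-methylidenespiro[5.5]undecane.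
Assumption: in step 1 the enantiomer of the Schiff-base ligand is the one that delivers the (R)-bromochloride.

Step 1
Reactants: 1 3-methylbut-2-en-1-ol
Product: 2 (2R)-2-bromo-3-chloro-3-methylbutan-1-ol
Conditions: NBS, ClTi(OiPr)3, chiral tridentate Schiff-base ligand (20 mol%), hexanes, −20 °C
Reagents that add atoms: N-bromosuccinimide (O=C1CCC(=O)N1Br); chlorotitanium triisopropoxide (CC(C)O[Ti](Cl)(OC(C)C)OC(C)C)
Why: Titanium/Schiff-base-catalysed enantioselective bromochlorination of an allylic alcohol: anti addition with Br+ from NBS at C2 and titanium-bound chloride delivered to the distal tertiary carbon, the ligand enantiomer fixing the C–Br stereocentre as R (the later C10).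

Step 2
Reactants: 2 (2R)-2-bromo-3-chloro-3-methylbutan-1-ol
Product: 3 (2R)-2-bromo-3-chloro-3-methylbutyl trifluoromethanesulfonate
Conditions: Tf2O, pyridine, CH2Cl2, −78 °C
Reagents that add atoms: trifluoromethanesulfonic anhydride (O=S(=O)(OS(=O)(=O)C(F)(F)F)C(F)(F)F)
Why: O-Sulfonylation of the primary alcohol gives a leaving group reactive enough for C–C bond formation at low temperature, and the C–Br stereocentre is not involved.

Step 3
Reactants: 3 (2R)-2-bromo-3-chloro-3-methylbutyl trifluoromethanesulfonate; 4 prop-2-en-1-yl 3-oxobutanoate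
Product: 6 prop-2-en-1-yl (6R)-6-bromo-7-chloro-7-methyl-3-oxooctanoate, via acetoacetate dianion 5 (not isolated)
Conditions: 4, NaH then n-BuLi, THF, 0 °C; then 3, −78 → −20 °C; aqueous quench
Reagents that add atoms: none
Why: γ-Alkylation of a β-keto ester dianion, whose terminal carbanion is the more reactive site, by SN2 displacement of the primary triflate; the stereocentre is untouched.

Step 4
Reactants: 6 prop-2-en-1-yl (6R)-6-bromo-7-chloro-7-methyl-3-oxooctanoate
Product: 7 prop-2-en-1-yl (1R,3R)-3-bromo-2,2-dimethyl-6-oxocyclohexane-1-carboxylate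
Conditions: (CF3)2CHOH, 0 °C → rt
Reagents that add atoms: none
Why: Solvolytic bromonium-ion cyclisation: the tertiary chloride ionises with anchimeric help from the vicinal bromine and the β-keto ester enol attacks the tertiary carbon of the bromonium ion anti to bromine (6-(enolendo)-exo closure through a chair), so the C–Br configuration is carried over and ring B forms with equatorial bromine; C1 is epimerisable and is lost in step 5.

Step 5
Reactants: 7 prop-2-en-1-yl (1R,3R)-3-bromo-2,2-dimethyl-6-oxocyclohexane-1-carboxylate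
Product: 10 (4R)-4-bromo-3,3-dimethyl-2-methylidenecyclohexan-1-one, via β-keto acid 8 (not isolated), via Mannich adduct 9 (not isolated)
Conditions: Pd(PPh3)4 (2 mol%), morpholine, THF, 0 °C; then aq. CH2O, 45 °C
Reagents that add atoms: formaldehyde (C=O)
Why: Palladium-catalysed deallylation to the β-keto acid followed by decarboxylative Mannich methylenation (the aminomethyl acid loses CO2 and amine) places the exocyclic enone regiospecifically at the carbon next to the CMe2 group.

Step 6
Reactants: 10 (4R)-4-bromo-3,3-dimethyl-2-methylidenecyclohexan-1-one; 11 2-bromoethyl trifluoromethanesulfonate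
Product: 14 (2S,4R)-4-bromo-2-(2-bromoethyl)-3,3-dimethyl-2-(prop-2-en-1-yl)cyclohexan-1-one, via silyl enol ether 12 (not isolated), via lithium enolate 13 (not isolated)
Conditions: CH2=CHMgBr, CuBr·SMe2 (10 mol%), Me3SiCl, THF, −78 °C; then MeLi, 0 °C; then 11, −78 → 0 °C
Reagents that add atoms: vinylmagnesium bromide (C=C[Mg]Br)
Why: Copper-catalysed conjugate addition to the s-cis enone with silyl trapping fixes the enolate regiochemistry, and the lithium enolate regenerated with MeLi is C-alkylated by the triflate on the face opposite the pseudoaxial methyl of the adjacent CMe2 carbon (bromine pseudoequatorial), which puts the bromoethyl arm trans and the allyl arm cis to bromine and so sets the quaternary centre (later C6).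

Step 7
Reactants: 14 (2S,4R)-4-bromo-2-(2-bromoethyl)-3,3-dimethyl-2-(prop-2-en-1-yl)cyclohexan-1-one
Product: 16 2-[(1S,3R)-3-bromo-1-(2-bromoethyl)-2,2-dimethyl-6-oxocyclohexyl]acetaldehyde, via ozonide 15 (not isolated)
Conditions: O3, CH2Cl2, −78 °C; then PPh3
Reagents that add atoms: ozone (O=[O+][O-])
Why: Ozonolysis of the only alkene with reductive work-up shortens the allyl arm to the acetaldehyde arm.

Step 8
Reactants: 16 2-[(1S,3R)-3-bromo-1-(2-bromoethyl)-2,2-dimethyl-6-oxocyclohexyl]acetaldehyde
Product: 17 (2S,4R)-4-bromo-2-(2-bromoethyl)-2-[(2Z)-3-iodobut-2-en-1-yl]-3,3-dimethylcyclohexan-1-one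
Conditions: [Ph3PEt]I, n-BuLi, THF; I2, −78 °C; NaN(SiMe3)2; then 16, −78 → −20 °C
Reagents that add atoms: ethyltriphenylphosphonium iodide (CC[P+](c1ccccc1)(c1ccccc1)c1ccccc1.[I-]); iodine ([I][I])
Why: Stork–Zhao-type Wittig olefination with the α-iodo ylide converts the aldehyde into the (Z)-2-iodoalkene (iodine cis to the chain) while the hindered ketone is left alone.

Step 9
Reactants: 17 (2S,4R)-4-bromo-2-(2-bromoethyl)-2-[(2Z)-3-iodobut-2-en-1-yl]-3,3-dimethylcyclohexan-1-one
Product: 18 (2S,4R)-4-bromo-2-[(2Z)-3-iodobut-2-en-1-yl]-2-(2-iodoethyl)-3,3-dimethylcyclohexan-1-one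
Conditions: NaI, acetone, 50 °C
Reagents that add atoms: sodium iodide ([Na+].[I-])
Why: Finkelstein exchange takes place only at the primary bromide, since the neopentyl-type secondary bromide and the alkenyl iodide do not undergo SN2 substitution.

Step 10
Reactants: 18 (2S,4R)-4-bromo-2-[(2Z)-3-iodobut-2-en-1-yl]-2-(2-iodoethyl)-3,3-dimethylcyclohexan-1-one
Product: 20 (6R,10R)-10-bromo-3,11,11-trimethylspiro[5.5]undec-2-en-7-one, via alkylzinc iodide 19 (not isolated)
Conditions: Zn dust, LiCl, THF, 25 °C; then PdCl2(dppf) (5 mol%), 40 °C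
Reagents that add atoms: none
Why: Zinc inserts into the primary C–I bond (19), zerovalent palladium adds oxidatively to the alkenyl C–I bond with retention of the (Z) geometry, the alkyl group passes from zinc to palladium within the molecule, and reductive elimination from the seven-membered palladacycle forms C3–C4. The closest known reaction type is the intramolecular sp3–sp2 Negishi coupling, with the intramolecular B-alkyl Suzuki cyclisation of ω-borylalkyl haloalkenes to cycloalkenes as the nearest ring-forming analogue. Ring A closes as a six-membered ring by C(sp2)–C(sp3) bond formation in which the double bond stays inside the ring (endocyclic mode), which is possible only because iodine and the C1 chain are cis on the alkene. No stereocentre is created; C6 and C10 are not touched, and the position of the only ring A double bond (C2=C3, on the arm cis to the C10 bromine) is fixed by the precursor. The step needs chemoselective metalation, which the substrate secures through the much faster zinc insertion into a primary alkyl iodide than into the alkenyl iodide or the hindered secondary bromide, and through the inertness of alkylzinc halides toward the hindered ketone.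

Step 11
Reactants: 20 (6R,10R)-10-bromo-3,11,11-trimethylspiro[5.5]undec-2-en-7-one
Product: 21 (6R,7R,10R)-10-bromo-3,11,11-trimethylspiro[5.5]undec-2-en-7-ol
Conditions: Al(OiPr)3 (30 mol%), i-PrOH, 80 °C, equilibrating
Reagents that add atoms: none
Why: Meerwein–Ponndorf–Verley reduction under equilibrating conditions should give the thermodynamically preferred equatorial C7 alcohol (trans to the C10 bromine), because the axial epimer suffers a 1,3-diaxial contact with the axial C11 methyl; this sets C7 (R), a temporary stereocentre.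

Step 12
Reactants: 21 (6R,7R,10R)-10-bromo-3,11,11-trimethylspiro[5.5]undec-2-en-7-ol
Product: 22 (2S,3S,6R,7R,10R)-10-bromo-2-chloro-3,11,11-trimethyl-3,7-epoxyspiro[5.5]undecane
Conditions: NCS, Ph3P=S (10 mol%), CH2Cl2, −20 → 0 °C
Reagents that add atoms: N-chlorosuccinimide (O=C1CCC(=O)N1Cl)
Why: Chloro-cycloetherification: Cl+ adds to the C2=C3 double bond and the C7 hydroxyl, held 1,4 to C3 across ring A as in a terpineol, closes the 2-oxabicyclo[2.2.2]octane at the tertiary carbon (Markovnikov, ring A as a boat), so anti addition places chlorine on C2 on the face away from the oxygen bridge (cis to C11), setting C2 (S) and the C3–O bond cis to C7.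

Step 13
Reactants: 22 (2S,3S,6R,7R,10R)-10-bromo-2-chloro-3,11,11-trimethyl-3,7-epoxyspiro[5.5]undecane
Product: 24 (2S,3S,6R,7R,10R)-3,10-dibromo-2-chloro-3,11,11-trimethylspiro[5.5]undecan-7-ol, via dimethylborinate 23 (not isolated)
Conditions: Me2BBr, CH2Cl2, −78 °C; then aq. NaHCO3
Reagents that add atoms: bromodimethylborane (CB(C)Br)
Why: Boron-bromide cleavage of the tertiary C3–O ether bond: boron binds the bridging oxygen, the C3–O bond ionises with the antiperiplanar C2–Cl bond shielding (bridging) the rear face, and bromide is returned from the bromoborate on the face the oxygen leaves, so bromine should replace oxygen with retention (double inversion) and end trans to chlorine, setting C3 (S).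

Step 14
Reactants: 24 (2S,3S,6R,7R,10R)-3,10-dibromo-2-chloro-3,11,11-trimethylspiro[5.5]undecan-7-ol
Product: 25 (2S,3S,6R,10R)-3,10-dibromo-2-chloro-3,11,11-trimethylspiro[5.5]undecan-7-one
Conditions: Dess–Martin periodinane, CH2Cl2, 0 °C
Reagents that add atoms: none
Why: Dess–Martin oxidation of the secondary alcohol under neutral conditions regenerates the C7 ketone without ionising the tertiary bromide.

Step 15
Reactants: 25 (2S,3S,6R,10R)-3,10-dibromo-2-chloro-3,11,11-trimethylspiro[5.5]undecan-7-one
Product: 26 obtusane, (2S,3S,6S,10R)-3,10-dibromo-2-chloro-3,11,11-trimethyl-7-methylidenespiro[5.5]undecane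
Conditions: Cp2Ti(μ-CH2)(μ-Cl)AlMe2, pyridine (trace), THF/toluene, −40 → 0 °C
Reagents that add atoms: Tebbe reagent (C[Al](C)C[Ti](Cl)(C1C=CC=C1)C1C=CC=C1)
Why: Tebbe methylenation (titanium methylidene, oxatitanacyclobutane) converts the hindered, enolisable ketone into the exocyclic methylene under non-basic conditions that should spare the tertiary bromide and the vicinal chloride.

**Compound list**
1 | 3-methylbut-2-en-1-ol | CC(C)=CCO | starting material
2 | (2R)-2-bromo-3-chloro-3-methylbutan-1-ol | OC[C@@H](Br)C(C)(C)Cl | intermediate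
3 | (2R)-2-bromo-3-chloro-3-methylbutyl trifluoromethanesulfonate | O=S(=O)(OC[C@@H](Br)C(C)(C)Cl)C(F)(F)F | intermediate
4 | prop-2-en-1-yl 3-oxobutanoate (allyl acetoacetate) | CC(=O)CC(=O)OCC=C | starting material
5 | sodium lithium dianion of 4 (formed in the flask) | [CH2-]C(=O)[CH-]C(=O)OCC=C.[Na+].[Li+] | intermediate
6 | prop-2-en-1-yl (6R)-6-bromo-7-chloro-7-methyl-3-oxooctanoate | C=CCOC(=O)CC(=O)CC[C@@H](Br)C(C)(C)Cl | intermediate
7 | prop-2-en-1-yl (1R,3R)-3-bromo-2,2-dimethyl-6-oxocyclohexane-1-carboxylate (keto form, C1 epimerisable) | C=CCOC(=O)[C@H]1C(=O)CC[C@@H](Br)C1(C)C | intermediate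
8 | (1R,3R)-3-bromo-2,2-dimethyl-6-oxocyclohexane-1-carboxylic acid (formed in the flask) | OC(=O)[C@H]1C(=O)CC[C@@H](Br)C1(C)C | intermediate
9 | (1S,3R)-3-bromo-2,2-dimethyl-1-(morpholin-4-ylmethyl)-6-oxocyclohexane-1-carboxylic acid (formed in the flask) | O=C1CC[C@@H](Br)C(C)(C)[C@]1(C(=O)O)CN1CCOCC1 | intermediate
10 | (4R)-4-bromo-3,3-dimethyl-2-methylidenecyclohexan-1-one | C=C1C(=O)CC[C@@H](Br)C1(C)C | intermediate
11 | 2-bromoethyl trifluoromethanesulfonate | BrCCOS(=O)(=O)C(F)(F)F | starting material
12 | {[(4R)-4-bromo-3,3-dimethyl-2-(prop-2-en-1-yl)cyclohex-1-en-1-yl]oxy}trimethylsilane (formed in the flask) | C=CCC1=C(O[Si](C)(C)C)CC[C@@H](Br)C1(C)C | intermediate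
13 | lithium (4R)-4-bromo-3,3-dimethyl-2-(prop-2-en-1-yl)cyclohex-1-en-1-olate (formed in the flask) | C=CCC1=C(O[Li])CC[C@@H](Br)C1(C)C | intermediate
14 | (2S,4R)-4-bromo-2-(2-bromoethyl)-3,3-dimethyl-2-(prop-2-en-1-yl)cyclohexan-1-one | O=C1CC[C@@H](Br)C(C)(C)[C@]1(CC=C)CCBr | intermediate
15 | (2S,4R)-4-bromo-2-(2-bromoethyl)-3,3-dimethyl-2-(1,2,4-trioxolan-3-ylmethyl)cyclohexan-1-one (formed in the flask, both epimers at the trioxolane carbon) | O=C1CC[C@@H](Br)C(C)(C)[C@]1(CC2OCOO2)CCBr | intermediate
16 | 2-[(1S,3R)-3-bromo-1-(2-bromoethyl)-2,2-dimethyl-6-oxocyclohexyl]acetaldehyde | O=C1CC[C@@H](Br)C(C)(C)[C@]1(CC=O)CCBr | intermediate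
17 | (2S,4R)-4-bromo-2-(2-bromoethyl)-2-[(2Z)-3-iodobut-2-en-1-yl]-3,3-dimethylcyclohexan-1-one | O=C1CC[C@@H](Br)C(C)(C)[C@]1(C/C=C(\I)C)CCBr | intermediate
18 | (2S,4R)-4-bromo-2-[(2Z)-3-iodobut-2-en-1-yl]-2-(2-iodoethyl)-3,3-dimethylcyclohexan-1-one | O=C1CC[C@@H](Br)C(C)(C)[C@]1(C/C=C(\I)C)CCI | intermediate
19 | {2-[(1S,3R)-3-bromo-1-[(2Z)-3-iodobut-2-en-1-yl]-2,2-dimethyl-6-oxocyclohexyl]ethyl}(iodo)zinc (formed in the flask) | O=C1CC[C@@H](Br)C(C)(C)[C@]1(C/C=C(\I)C)CC[Zn]I | intermediate
20 | (6R,10R)-10-bromo-3,11,11-trimethylspiro[5.5]undec-2-en-7-one | O=C1CC[C@@H](Br)C(C)(C)[C@]12CCC(C)=CC2 | intermediate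
21 | (6R,7R,10R)-10-bromo-3,11,11-trimethylspiro[5.5]undec-2-en-7-ol (hydroxyl equatorial, trans to Br) | O[C@@H]1CC[C@@H](Br)C(C)(C)[C@]12CCC(C)=CC2 | intermediate
22 | (2S,3S,6R,7R,10R)-10-bromo-2-chloro-3,11,11-trimethyl-3,7-epoxyspiro[5.5]undecane | O1[C@@H]2CC[C@@H](Br)C(C)(C)[C@]23CC[C@@]1(C)[C@@H](Cl)C3 | intermediate
23 | (2S,3S,6R,7R,10R)-3,10-dibromo-2-chloro-3,11,11-trimethylspiro[5.5]undecan-7-yl dimethylborinate (formed in the flask) | CB(C)O[C@@H]1CC[C@@H](Br)C(C)(C)[C@]12CC[C@](C)(Br)[C@@H](Cl)C2 | intermediate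
24 | (2S,3S,6R,7R,10R)-3,10-dibromo-2-chloro-3,11,11-trimethylspiro[5.5]undecan-7-ol | O[C@@H]1CC[C@@H](Br)C(C)(C)[C@]12CC[C@](C)(Br)[C@@H](Cl)C2 | intermediate
25 | (2S,3S,6R,10R)-3,10-dibromo-2-chloro-3,11,11-trimethylspiro[5.5]undecan-7-one | O=C1CC[C@@H](Br)C(C)(C)[C@]12CC[C@](C)(Br)[C@@H](Cl)C2 | intermediate
26 | obtusane, (2S,3S,6S,10R)-3,10-dibromo-2-chloro-3,11,11-trimethyl-7-methylidenespiro[5.5]undecane | C=C1CC[C@@H](Br)C(C)(C)[C@]12CC[C@](C)(Br)[C@@H](Cl)C2 | target

Total step count: 15. Longest linear sequence: 15 steps (1 to 26; 4 and 11 are bought).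

**Steps most likely to fail**

Step 13. The C3 cation may lose a proton to give alkenes. Bromide may also be captured on the wrong face once ring A has relaxed to its chair, or the tertiary bromide may re-ionise and equilibrate to the more stable axial epimer. The fallback drops the ether tether and sets out from ketone 20. Tetrabutylammonium dichlorobromate should add BrCl anti (bromine to C2, chloride to the tertiary C3) to give the trans-diaxial (2R,3R,6R,10R)-2,10-dibromo-3-chloro-3,11,11-trimethylspiro[5.5]undecan-7-one F1. Warming F1 in a polar, non-nucleophilic solvent should bring about the known diaxial-to-diequatorial 1,2-interchange of vicinal halogens, each halogen moving to the neighbouring carbon on its own face, driven by relief of the 1,3-diaxial Br/C7 contact. This returns to the route at ketone 25, and steps 11 to 14 are then not needed.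

Step 12. The β-chloro cation may lose a proton (ene-type allylic chlorination), the hydroxyl may close on C2 to the five-membered ether, or the carbinol may be oxidised by the N-chloro reagent. The fallback uses the ketone oxygen as the tether and sets out from ketone 20. With NCS in methanol the carbonyl oxygen should open the chloronium ion at C3, and methanol should trap the bridged oxocarbenium ion as the chloro ketal (2S,3S,6R,7R,10R)-10-bromo-2-chloro-7-methoxy-3,11,11-trimethyl-3,7-epoxyspiro[5.5]undecane F2 (either C7 epimer serves). Me2BBr then ionises the ketal and opens the C3–O bond with bromide, returning to the route at ketone 25 without steps 11, 13 and 14.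

Step 6. The hindered enolate may be alkylated on oxygen, may attack the bromine of the triflate (enolate bromination with loss of ethylene), or may show poor facial selectivity. The fallback sets out from enone 10 and goes through 12 and 13 as before, but traps the lithium enolate with 1-bromo-3-methylbut-2-ene, an allylic bromide that alkylates such enolates on carbon more reliably. This gives (2S,4R)-4-bromo-3,3-dimethyl-2-(3-methylbut-2-en-1-yl)-2-(prop-2-en-1-yl)cyclohexan-1-one F3. Ozone titrated against the more electron-rich trisubstituted double bond, with NaBH4 work-up at low temperature, should give (2S,4R)-4-bromo-2-(2-hydroxyethyl)-3,3-dimethyl-2-(prop-2-en-1-yl)cyclohexan-1-one F4. PPh3, I2 and imidazole convert it into (2S,4R)-4-bromo-2-(2-iodoethyl)-3,3-dimethyl-2-(prop-2-en-1-yl)cyclohexan-1-one F5. Ozonolysis of the remaining allyl group gives 2-[(1S,3R)-3-bromo-1-(2-iodoethyl)-2,2-dimethyl-6-oxocyclohexyl]acetaldehyde F6, and the olefination of step 8 applied to F6 returns to the route at 18.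

**Further compounds**
F1 | step 13 | (2R,3R,6R,10R)-2,10-dibromo-3-chloro-3,11,11-trimethylspiro[5.5]undecan-7-one | O=C1CC[C@@H](Br)C(C)(C)[C@]12CC[C@@](C)(Cl)[C@H](Br)C2
F2 | step 12 | (2S,3S,6R,7R,10R)-10-bromo-2-chloro-7-methoxy-3,11,11-trimethyl-3,7-epoxyspiro[5.5]undecane | O1[C@]2(OC)CC[C@@H](Br)C(C)(C)[C@]23CC[C@@]1(C)[C@@H](Cl)C3
F3 | step 6 | (2S,4R)-4-bromo-3,3-dimethyl-2-(3-methylbut-2-en-1-yl)-2-(prop-2-en-1-yl)cyclohexan-1-one | O=C1CC[C@@H](Br)C(C)(C)[C@]1(CC=C)CC=C(C)C
F4 | step 6 | (2S,4R)-4-bromo-2-(2-hydroxyethyl)-3,3-dimethyl-2-(prop-2-en-1-yl)cyclohexan-1-one | O=C1CC[C@@H](Br)C(C)(C)[C@]1(CC=C)CCO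
F5 | step 6 | (2S,4R)-4-bromo-2-(2-iodoethyl)-3,3-dimethyl-2-(prop-2-en-1-yl)cyclohexan-1-one | O=C1CC[C@@H](Br)C(C)(C)[C@]1(CC=C)CCI
F6 | step 6 | 2-[(1S,3R)-3-bromo-1-(2-iodoethyl)-2,2-dimethyl-6-oxocyclohexyl]acetaldehyde | O=C1CC[C@@H](Br)C(C)(C)[C@]1(CC=O)CCI
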